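The free catalyst is a small charge, 12 mM against 0.50 M of starting material, so a balance of the reagent can ignore its turnover and count material. Starting material binds the catalyst, reagent then joins, by-product leaves and target follows.

the same everywhere: free catalyst 12 mM
- south: starting material 0.25 M; reagent 0.50 M; run made earlier
- south-east: starting material 1 M; reagent 0.50 M; run made earlier
- north-west: starting material 0.50 M; reagent 0.75 M; run made earlier
- flask: starting material 0.50 M; reagent 0.500 M; time 15 min

- south (time / min: starting material / %, target / %): 0.500: 98.2, 0.6; 1.33: 94.4, 3.0; 2.50: 89.9, 7.4; 4.00: 85.0, 11.2; 5.00: 83.7, 15.0; 8.00: 73.6, 23.0; 10.0: 68.7, 28.6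
- south-east (time / min: starting material / %, target / %): 1.33: 97.5, 1.1; 2.50: 96.3, 2.4; 4.00: 94.2, 4.9; 5.00: 93.7, 4.9; 6.00: 92.0, 7.0; 8.00: 89.0, 9.6; 10.0: 85.9, 11.4
- north-west (time / min: starting material / %, target / %): 0.667: 97.8, 0.9; 1.33: 95.9, 2.2; 2.50: 93.9, 4.8; 5.00: 88.4, 9.8; 10.0: 78.4, 20.1

(scatter of a reading: 0.5 percentage points)

- percent here means starting material units held: one side product counts as two
- what is said of by-product includes idle adduct
- what was read earlier has a scatter of 0.5 percentage points, one standard deviation
- reactions considered so far: starting material + free catalyst <-> catalyst intermediate A; reagent + catalyst intermediate A -> catalyst intermediate B; catalyst intermediate B <-> by-product + catalyst intermediate C; catalyst intermediate C -> free catalyst + target; reagent + by-product <-> idle adduct; starting material + target -> side product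
- the earlier runs do not show how much of reagent is bound; that part of a forecast is a guess

1. part of the starting material that has reacted at 15 min
2. share of the unused reagent that is free and not bound as idle adduct, at 15 min

Let x be the starting material reacted, in M. Each unit takes at most one reagent and gives at most one by-product, so the unused reagent, free plus idle adduct, is at least [reagent]₀ − x, and idle adduct is at most x.

The north-west run has our [starting material] but more reagent, and we assume that extra reagent matters little. It lost 11.6 % up to 5.00 min and 10.0 % in the equal time after, so on that assumption holding its average of 0.01080 M min⁻¹ to 15 min gives our upper estimate of x, 0.162 M.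

From below, we follow that run to 10.0 min, then allow the south run's slower average of 0.007825 M min⁻¹. We take this as low enough, since by our upper estimate [starting material] stays above 0.338 M, more than the south run held at its start. That gives 0.147 M.

The free-reagent floor, 1 − x/([reagent]₀ − x), is the share left if no by-product stays unbound. At the upper x it is 52.1 %. The runs do not show how much reagent is bound, so the top stays open.

| | from below | from above |
|---|---|---|
| reacted | 29.4 % | 32.4 % |
| free share | 52.1 % | 100 % |

The forecast, 31 % (28.5 % to 33.5 %) and 80 % (55 % to 98 %), puts both points inside this bracket and says “The share of free reagent is not constrained by the data.”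

The flask gives 30.9 % reacted and 72.8 % free, both inside.

    starting material + free catalyst ⇌ catalyst intermediate A (K = 1.50 M⁻¹, k = 0.120 M⁻¹ s⁻¹)
    reagent + catalyst intermediate A → catalyst intermediate B (k = 1.20 M⁻¹ s⁻¹)
    catalyst intermediate B ⇌ by-product + catalyst intermediate C (K = 32.0 M, k = 0.0330 s⁻¹)
    catalyst intermediate C → free catalyst + target (k = 0.0620 s⁻¹)
    reagent + by-product ⇌ idle adduct, settled at all times (K = 7.00 M⁻¹)
    starting material + target → side product (k = 6.60 × 10⁻⁵ M⁻¹ s⁻¹)

The flask stands at 30.9 % reacted mainly because it is read at 15 min: with that early reading taken away and the flask left to 150 min, it reaches 95.6 %. At 15 min the flask's free share of 72.8 % stands above the floor of 52.1 %, with 0.0533 M of by-product unbound beside 0.0945 M of idle adduct. In the neighbour flask with 0.30 M of starting material, 40.8 % reacted, so the floor there is 67.6 %; the computed free share of that neighbour flask is 78.9 %.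

The numbers in the tables are simulated from invented constants, and the scatter is random.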